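Its constants were drawn at random within sensible limits; what happens was integrated by code.

An [intermediate] of 0.0240 M, the decomposition constant over the coupling constant, which I call the crossover concentration κ, is where partner goes equally fast to product and to decomposed reagent.

    partner + intermediate → product (k1 = 0.50 /M/s)
    substrate → intermediate (k2 = 1.0 /s)
    partner → decomposed reagent (k3 = 0.012 /s)

| flask | substrate | partner | time | remark |
|---|---|---|---|---|
| zeta | 0.10 M | 0.100 M | 50 s | plug flow through a tube for 50 s, no back-mixing |
| epsilon | 0.10 M | 0.100 M |  | one stirred flow tank at steady state, fed with the mixture as stated, mean residence time 50 s |
| alpha | 0.10 M | 0.100 M | 50 s | a closed flask charged with all of it at once and left for 50 s |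
| theta | 0.10 M (fed, over 25.0 s) | 0.100 M | 50 s | all but substrate at the start; substrate goes in evenly over 25.0 s, the run ends at 50 s |

- the set-up with the highest amount of intermediate at the outlet or at the end, in percent of the substrate put in ("none" if the first two lie within 2 percentage points) (zeta / epsilon / alpha / theta / none)
- amount of intermediate at the outlet or at the end, in percent of the substrate put in, zeta
- amount of intermediate at the outlet or at the end, in percent of the substrate put in, epsilon
- amount of intermediate at the outlet or at the end, in percent of the substrate put in, alpha
- amount of intermediate at the outlet or at the end, in percent of the substrate put in, theta

Coupling at the charged [partner] halves intermediate in 14 s, well inside the run of 50 s. But substrate has a half-life of 0.69 s, far shorter than that, so in zeta and alpha I start with the intermediate as charged. Partner's half-life by decomposition is 58 s, longer than the coupling's, yet comparable with the run, so I keep it. Dividing the two rate laws gives d[partner]/d[intermediate] = 1 + κ/[intermediate]. So [partner] − [intermediate] − κ ln([intermediate]/charge) holds its starting value, zero for equal charges. At the start [intermediate] is the charge; at the other end [partner] reaches zero, and a trial with one Newton step puts [intermediate] there at 0.0293 M, or 29.3% of the substrate. That is my estimate of where intermediate stops in zeta and alpha, and I expect both above it at the asked time. I give no number for epsilon or theta.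

The forecast names epsilon, with 38.4% for zeta, 52.9% for epsilon, 38.4% for alpha and 48.9% for theta, noting that “Zeta and alpha are the same calculation”.

The simulation gives epsilon, with 38.3%, 52.8%, 38.3% and 49.0% in that order.

Zeta at 500 s reads 30.0%, with partner at 0%, against my 29.3%. The neighbour of zeta charged with 0.25 M of substrate starts the same relation at partner minus charge, so zero [partner] means [intermediate] = 0.150 M − κ ln([intermediate]/charge). Two rounds of substitution give 0.162 M, then 0.160 M, which is 64.0% of its substrate. At 50.0 s that flask holds 64.9% of its substrate as intermediate, with partner at 0.716% of its charge.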